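I decided to read this flask from the tails of the two earlier runs, not from their peaks, treating target as fed from the starting material by a pseudo-first-order feed and lost by a first-order step of its own, so that its fraction of the charge is feed/(loss − feed) times the difference of the two decaying exponentials.

| setting | south-west | west | flask |
|---|---|---|---|
| starting material | 2.8 M | 2 M | 2.0 M |
| catalyst | 5 mol% | 5 mol% | 5 mol% |
| added ligand | 210 mM | 320 mM | 210 mM |
| remark | run made earlier | run made earlier |  |
| time |  |  | 2.0 min |

| run | time / min | target / % |
|---|---|---|
| south-west | 0.167 | 15.9 |
| south-west | 0.333 | 19.1 |
| south-west | 0.667 | 13.5 |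
| south-west | 1.33 | 4.6 |
| south-west | 2.50 | 0.2 |
| west | 0.167 | 6.1 |
| west | 0.200 | 8.2 |
| west | 0.500 | 9.4 |
| west | 1.00 | 5.7 |
| west | 2.50 | 2.0 |

(standard deviation of a reading: 1 percentage point)

- the analysis behind the earlier runs scatters by 1 percentage point, standard deviation

* when, up to 2.0 min, the flask holds most target
* the amount of target, in percent of the starting material charged, at that time
* the first time at which target reaches 6.7 %, in the same percent, in min

Between two late readings of each run the south-west tail fell at 1.62 min⁻¹, and the west tail at 0.698 min⁻¹, a rougher reading, its last point being 2.0 % with a scatter of 1 percentage point. Carried back to zero time, the south-west tail gave a fraction of 39.9 %, which in the closed form is feed/(loss − feed), so I read a loss of 5.70 min⁻¹ and assumed the flask shared it. For the flask, which lies between the runs, I took the geometric mean of the tails as its feed, 1.06 min⁻¹.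

That made a ladder. Target's loss had a half-life of 0.122 min, shorter than the feed's 0.654 min, and both were shorter than the 2.0 min allowed. So target should catch up early and then fall with the starting material. The height depends on the feed ratio, feed rate over loss rate, 0.187, raised to the power 1/(1 − ratio): I expected 12.7 % at 0.363 min. Without any loss, target would reach the asked level at 0.0629 min, so I expected it somewhat later.

The forecast said 13 % at 0.38 min, first reaching the level at 0.1 min, later than my no-loss time, on the grounds that “The flask shares its starting material with west and its ligand with south-west”.

The flask gave 13.4 % at 0.355 min, and reached the level at 0.0752 min.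

    target → over-reaction product (k = 0.0880 s⁻¹)
    catalyst + added ligand ⇌ idle complex, settled at all times (K = 60.0 L mol⁻¹)
    starting material + catalyst ⇌ target + catalyst, rate k3*[starting material]*[catalyst] forward; the back reaction follows from the equilibrium constant (K = 2.00, k = 1.60 L mol⁻¹ s⁻¹)
    starting material + catalyst ⇌ isomer of the product + catalyst, rate k4*[starting material]*[catalyst] forward; the back reaction follows from the equilibrium constant (K = 1.30, k = 0.0180 L mol⁻¹ s⁻¹)

In the flask, target's half-life by passing into over-reaction product was 0.13 min, shorter than the 0.401 min relaxation half-life of starting material and target at 2.00 min. At 2.00 min the flask held 2.97 % of target beside 12.4 % of starting material. With target's loss now taken from the scheme as 5.28 min⁻¹, the 12 % of starting material left in the flask, read as a single first-order fall, gives a feed of 1.04 min⁻¹, a feed ratio of 0.197 and a peak of 13.2 %. The neighbouring flask with 2 mol% of catalyst kept 52 %, which read the same way gives a feed ratio of 0.0626 and a peak of 5.20 %, against the 5.15 % that flask reached.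

(All runs were generated by integration on assumed constants; noise was put on by code.)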